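27.5 min is the life of the substrate as I read it from the ochre run: the mean of its last two readings divided by its slope up to 15.0 min. This takes the bend in the curve to be first-order loss of substrate.

| setting | ochre | birch | oak |
|---|---|---|---|
| substrate | 22 mM | 20 mM | 6.0 mM |
| gas phase | 1 mM (held) | 1.0 mM (held) | 1.0 mM (held) |
| remark | run made earlier |  |  |
| time |  | 80 min | 80 min |

- ochre (time / min: target / %): 8.00: 5; 15.0: 9; 25.0: 11; 30.0: 12; 40.0: 17; 50.0: 16

(readings scatter by 1.5 percentage points)

- the earlier runs were read with a standard deviation of 1.5 percentage points
- at the start none of the gas phase is in solution

- the flask that ends with the higher amount of target, in percent of the substrate charged, or "neither" when 2 percentage points or less lies between them (birch / oak / neither)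
- final target, as a percentage of the substrate charged, in birch
- final target, as a percentage of the substrate charged, in oak

I assume that the dissolved gas follows the substrate closely (quasi-steady state), so I treat a flask whose substrate has fallen to some level as running on like one charged at that level. On that assumption, the late ochre run stands in for oak. Between the mean times 27.5 min and 45.0 min, this life takes the substrate from 0.368 to 0.195 of the ochre charge, and oak's charge, 0.273 of it, lies inside that span. The ochre readings then give 28.9 % as the tail share, the target gained per substrate spent in that stretch. Before the stretch, the head share is 18.2 %.

By 80 min my reckoning leaves 0.0545 of a charge, so I count it as spent. Substrate above the level 0.368 of the ochre charge yields the head share, and substrate below it the tail share. Oak starts below that level, so I commit to 28.9 % for oak and 22.5 % for birch, with oak as the higher.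

The weak link is the life. Reforged from the first reading, it becomes 26.4 min, and the tail share stays at 29.2 %. Its scatter, about 8.7 percentage points, remains.

The forecast also leans to oak, “with wide uncertainty”, giving 28 % there and 19 % in birch, lower than mine.

Oak ends at 28.8 % and birch at 18.2 %, so oak ends higher. Conversion in oak reaches 99.7 %, so its end value is a share of a spent charge. My tail share of 28.9 % stands close to that oak value, while my birch figure stands 4.3 points too high.

    gas phase ⇌ dissolved gas, rate k1*(csat - [dissolved gas]) (kL = 0.00340 s⁻¹)
    substrate + dissolved gas → target (k = 0.630 M⁻¹ s⁻¹)
    substrate → side product A (k = 6.40 × 10⁻⁴ s⁻¹)
    substrate + target → side product B (k = 0.0260 M⁻¹ s⁻¹)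
    target ⇌ isomer of the product (K = 6.70, k = 3.40 × 10⁻⁵ s⁻¹)

In a neighbour flask like oak but charged with 15 mM, the two shares give 24.0 %. The flask gives 21.1 %.

The numbers in the tables were generated by integration for substances that don't exist.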